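The constants used here stand for no real mixture; the result is computed.

Two questions stand on this flask, and a single count of turnovers answers both.

free monomer 0.19 M; initiator 5.9 mol%; impurity 7.5 mM; time 6.0 d

    free monomer + initiator → living end + monomer in chains (k1 = 9.24 /M/h)
    free monomer + living end → monomer in chains + living end, rate k2*[living end]*[free monomer] (k2 = 1.53 /M/h)
    initiator + impurity → spent initiator A (k3 = 265 /M/h)
    2 living end → dead end B (k4 = 115 /M/h)

- where a step has two of a species, its rate is k times that concentration squared, and two are used at each turn
- the average divides the monomer in chains by the number of chains begun, living and dead together
- run time (flask): 6.0 d

1. average number of monomer units in a chain (chains begun, living or dead) at 6.0 d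
2. part of the free monomer that has reacted at 6.0 d

**First instants.** Free monomer and impurity both draw on the initiator, their opening rates standing at 0.88 to one. The initiator's half-life against the impurity is 0.35 h, far shorter than the run, so the sharing belongs to the first hours. Since both steps use the same initiator, the logarithmic falls of free monomer and impurity keep the ratio 0.0349, the selectivity factor. Suppose the impurity falls to exp(-1) of its charge. Free monomer then spends about 0.0349 of its charge on initiation, and the impurity takes 2.50 % on the same scale. Together these come close to the initiator's 5.9 mol%, so the supposed fall is nearly right. Chains begun are therefore 3.40 % of the free monomer charged.

**The middle.** Living ends now pair off, with a first half-life of 0.672 h, short against the run. During that time a living end adds on average 0.195 of a unit, less than one, with free monomer taken at its charge.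

**The end.** Second-order decay stretches each successive half-life, so the additions grow with a logarithm. Over the 214 first half-lives in the run, the 0.195 is multiplied by ln(1 + 214). That product, 1.05, is the turnovers per chain: the units a chain begun adds after its first. My count gives 2.05 units per chain and 6.97 % reacted.

**The forecast.** It gave 2 and 6.8 %, holding that “Fast second-order termination then kills the living ends”.

**What ran.** The flask gives 2.05 and 6.97 %. Initiation reached the midpoint of its turnover by 0.245 h, and at 6.00 d the initiator stood at 0 % of its charge, the impurity at 37 % of its own. Growth ran on among the thinning living ends, with 88 % of its turnover behind it at 3.00 d, and ended at 1.05 units per chain after the first, against the 1.05 turnovers counted. The neighbour flask, with 0.076 M of free monomer, had 59 % of its impurity and 0 % of its initiator left at the end, so chains begun there are 1.83 % of its free monomer charged and its first half-life is 3.12 h. The same count there gives 1.40 turnovers per chain, hence 2.40 units and 4.39 % reacted, and that neighbour flask gives 2.38 and 4.37 %.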